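The quinone ring (C1=O, C2–OH, C3–CH2R, C4=O, C5–OMe, C6–H) is the enol of a cyclohex-5-ene-1,2,4-trione, so its C2–C3 bond is a Claisen retron: C2/C4 are 1,3-dioxygenated and C1/C2 form an oxalyl unit. Everything rests on a Dieckmann-type closure in which the ketone enolate carbon that becomes C3 is acylated by the α-keto ester carbon that becomes C2, giving the complete, regiodefined hydroxy-methoxy-quinone at its final oxidation level in one operation. The precursor is an acyclic (3E)-4-methoxy-2,5-dioxohept-3-enoate, unmasked from a 5-alkyl-4-methoxyfuran-2-carboxylate with singlet oxygen. The terpenoid half, including C3 (former C12), comes from (+)-sclareolide by a cationic hydride/methyl shift cascade.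

Key step: step 9

Assumption: (+)-sclareolide and 3-methoxyfuran are taken as purchasable; terpenoid carbons are numbered as in sclareolide (C8 carbinol carbon, C9 and C10 its ring neighbours, C11 methylene, C12 lactone carbonyl carbon).

Abbreviation used in names: OHN = (1R,2S)-1,2,5,5-tetramethyl-1,2,3,4,5,6,7,8-octahydronaphthalen-1-yl.

Step 1
Reactants: 1 (+)-sclareolide
Product: 2 (1R,2R,4aS,8aS)-1-(2-hydroxyethyl)-2,5,5,8a-tetramethyldecahydronaphthalen-2-ol (8α,12-diol)
Conditions: LiAlH4, THF, 0 °C → rt
Reagents that add atoms: none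
Why: Hydride reduction of the γ-lactone to the 1,4-diol, with no stereocentre touched.

Step 2
Reactants: 2 8α,12-diol
Product: 3 2-[(1R,2R,4aS,8aS)-2-hydroxy-2,5,5,8a-tetramethyldecahydronaphthalen-1-yl]ethyl acetate
Conditions: Ac2O, pyridine, DMAP (cat.), CH2Cl2, 0 °C
Reagents that add atoms: acetic anhydride, CC(=O)OC(C)=O
Why: DMAP-catalysed acylation should discriminate the primary hydroxyl from the hindered tertiary one.

Step 3
Reactants: 3 hydroxy acetate
Product: 4 2-(OHN)ethyl acetate
Conditions: BF3·OEt2, CH2Cl2, −78 → −10 °C; then Et3N, aq. NaHCO3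
Reagents that add atoms: none
Why: Ionisation of the tertiary C8 alcohol should start a Wagner–Meerwein (friedo) cascade of the kind established for drim-8-enes with BF3·OEt2, in which the axial 9α-H shifts suprafacially to C8 (leaving 8β-Me, 2S), the 10β-methyl shifts to the β-face of C9 (1R) and loss of H5 gives the tetrasubstituted Δ5(10) alkene, the rigid trans-decalin fixing both new stereocentres.

Step 4
Reactants: 4 rearranged acetate
Product: 5 2-(OHN)ethan-1-ol
Conditions: K2CO3 (cat.), MeOH, rt
Reagents that add atoms: none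
Why: Base-catalysed transesterification removes the acetate without touching the alkene.

Step 5
Reactants: 5 rearranged alcohol
Product: 6 (1R,2S)-1-(2-iodoethyl)-1,2,5,5-tetramethyl-1,2,3,4,5,6,7,8-octahydronaphthalene
Conditions: I2, PPh3, imidazole, CH2Cl2, 0 °C → rt
Reagents that add atoms: iodine, II
Why: Appel-type iodination of the unhindered primary alcohol by SN2 at C12, to which the hindered alkene should be inert.

Step 6
Reactants: 6 rearranged iodide; 7 3-methoxyfuran
Product: 9 3-methoxy-2-[2-(OHN)ethyl]furan, via 2-lithio-3-methoxyfuran 8 (not isolated)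
Conditions: 7 (excess), n-BuLi, THF, −78 → 0 °C; then 6, DMPU, −78 °C → rt
Reagents that add atoms: none
Why: α-Lithiation of 3-methoxyfuran at C2 (between ring oxygen and OMe) followed by SN2 alkylation with the primary iodide joins C12 to the furan carbon that will become the C4 ketone of the quinone.

Step 7
Reactants: 9 2-alkyl-3-methoxyfuran
Product: 11 methyl 4-methoxy-5-[2-(OHN)ethyl]furan-2-carboxylate, via 5-lithiofuran 10 (not isolated)
Conditions: n-BuLi, TMEDA, THF, −78 → −20 °C; then inverse addition to ClCO2Me, −78 °C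
Reagents that add atoms: methyl chloroformate, COC(=O)Cl
Why: The only remaining α-hydrogen of the furan (C5) is the most acidic site, so lithiation and trapping with the chloroformate should install the ester that supplies the oxalyl carbons.

Step 8
Reactants: 11 furoate
Product: 13 methyl (3E)-4-methoxy-2,5-dioxo-7-(OHN)hept-3-enoate, via furan endoperoxide 12 (not isolated)
Conditions: O2, hν (visible), tetraphenylporphyrin (cat.), CH2Cl2, −78 °C; then Me2S, −78 → 0 °C
Reagents that add atoms: dioxygen, O=O
Why: Dye-sensitised [4+2] addition of singlet oxygen to the electron-rich methoxyfuran and sulfide reduction of the endoperoxide is the known furan-to-cis-enedione opening, the ring fixing the cis-diacyl (3E) geometry, while the alkene flanked by two quaternary carbons should react far more slowly.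

Step 9
Reactants: 13 cis-enedione α-keto ester
Product: 16 2-hydroxy-5-methoxy-3-[(OHN)methyl]cyclohexa-2,5-diene-1,4-dione, via sodium enolate 14 (not isolated), via sodium quinonoxide 15 (not isolated)
Conditions: NaOMe, MeOH–THF, argon, 0 °C → rt; then 0.5 M aq. HCl, 0 °C
Reagents that add atoms: none
Why: Methoxide reversibly deprotonates C6 of 13, the only enolisable carbon, and enolate 14 attacks the ester carbonyl C1, made unusually electrophilic by the adjacent C2 ketone; loss of methoxide and deprotonation of the resulting cyclohex-5-ene-1,2,4-trione give quinonoxide 15, a doubly vinylogous carboxylate whose formation is the thermodynamic sink of this Dieckmann condensation. The closest known chemistry is the Fichter synthesis of 2,5-dihydroxy-1,4-benzoquinones by Claisen condensation of α-keto esters, together with the alkoxide-induced rearrangement of ylidene lactones to cyclic 1,3-diones. The six-membered ring closes in the 6-(enolendo)-exo-trig mode, whereas attack on the C2 ketone would be a 5-(enolendo)-exo-trig aldol that is disfavoured and reversible, as is O-acylation to the enol lactone. No stereocentre is formed and the two decalin stereocentres are remote from any acidic site. The step needs C- over O-acylation, six- over five-membered closure and retention of the methoxy position: the first two are secured because only the C-acylated product leaves the equilibrium as its anion, the third by the furan-derived placement of OMe on C4, where methoxide addition–elimination is degenerate and merely funnels any trans-diacyl isomer into the cyclisable cis form.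

Compound list
1 | (+)-sclareolide, (3aR,5aS,9aS,9bR)-3a,6,6,9a-tetramethyldecahydronaphtho[2,1-b]furan-2(1H)-one | O=C1C[C@H]2[C@](C)(O1)CC[C@H]1C(C)(C)CCC[C@]21C | starting material
2 | (1R,2R,4aS,8aS)-1-(2-hydroxyethyl)-2,5,5,8a-tetramethyldecahydronaphthalen-2-ol | OCC[C@H]1[C@](C)(O)CC[C@H]2C(C)(C)CCC[C@]12C | intermediate
3 | 2-[(1R,2R,4aS,8aS)-2-hydroxy-2,5,5,8a-tetramethyldecahydronaphthalen-1-yl]ethyl acetate | CC(=O)OCC[C@H]1[C@](C)(O)CC[C@H]2C(C)(C)CCC[C@]12C | intermediate
4 | 2-[(1R,2S)-1,2,5,5-tetramethyl-1,2,3,4,5,6,7,8-octahydronaphthalen-1-yl]ethyl acetate | CC(=O)OCC[C@@]1(C)C2=C(CC[C@@H]1C)C(C)(C)CCC2 | intermediate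
5 | 2-[(1R,2S)-1,2,5,5-tetramethyl-1,2,3,4,5,6,7,8-octahydronaphthalen-1-yl]ethan-1-ol | OCC[C@@]1(C)C2=C(CC[C@@H]1C)C(C)(C)CCC2 | intermediate
6 | (1R,2S)-1-(2-iodoethyl)-1,2,5,5-tetramethyl-1,2,3,4,5,6,7,8-octahydronaphthalene | ICC[C@@]1(C)C2=C(CC[C@@H]1C)C(C)(C)CCC2 | intermediate
7 | 3-methoxyfuran | COc1ccoc1 | starting material
8 | (3-methoxyfuran-2-yl)lithium | [Li]c1occc1OC | intermediate (not isolated)
9 | 3-methoxy-2-{2-[(1R,2S)-1,2,5,5-tetramethyl-1,2,3,4,5,6,7,8-octahydronaphthalen-1-yl]ethyl}furan | COc1ccoc1CC[C@@]1(C)C2=C(CC[C@@H]1C)C(C)(C)CCC2 | intermediate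
10 | (4-methoxy-5-{2-[(1R,2S)-1,2,5,5-tetramethyl-1,2,3,4,5,6,7,8-octahydronaphthalen-1-yl]ethyl}furan-2-yl)lithium | COc1cc([Li])oc1CC[C@@]1(C)C2=C(CC[C@@H]1C)C(C)(C)CCC2 | intermediate (not isolated)
11 | methyl 4-methoxy-5-{2-[(1R,2S)-1,2,5,5-tetramethyl-1,2,3,4,5,6,7,8-octahydronaphthalen-1-yl]ethyl}furan-2-carboxylate | COC(=O)c1cc(OC)c(CC[C@@]2(C)C3=C(CC[C@@H]2C)C(C)(C)CCC3)o1 | intermediate
12 | methyl 5-methoxy-4-{2-[(1R,2S)-1,2,5,5-tetramethyl-1,2,3,4,5,6,7,8-octahydronaphthalen-1-yl]ethyl}-2,3,7-trioxabicyclo[2.2.1]hept-5-ene-1-carboxylate (both bridgehead diastereomers, which converge) | COC(=O)C12OOC(CC[C@@]3(C)C4=C(CC[C@@H]3C)C(C)(C)CCC4)(O1)C(OC)=C2 | intermediate (not isolated)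
13 | methyl (3E)-4-methoxy-2,5-dioxo-7-[(1R,2S)-1,2,5,5-tetramethyl-1,2,3,4,5,6,7,8-octahydronaphthalen-1-yl]hept-3-enoate (acyl groups cis) | COC(=O)C(=O)/C=C(OC)\C(=O)CC[C@@]1(C)C2=C(CC[C@@H]1C)C(C)(C)CCC2 | intermediate
14 | sodium C5–C6 enolate of 13, methyl (3E)-4-methoxy-2-oxo-5-oxido-7-[(1R,2S)-1,2,5,5-tetramethyl-1,2,3,4,5,6,7,8-octahydronaphthalen-1-yl]hepta-3,5-dienoate sodium salt | COC(=O)C(=O)/C=C(OC)\C([O-])=CC[C@@]1(C)C2=C(CC[C@@H]1C)C(C)(C)CCC2.[Na+] | intermediate (not isolated)
15 | sodium 4-methoxy-3,6-dioxo-2-{[(1R,2S)-1,2,5,5-tetramethyl-1,2,3,4,5,6,7,8-octahydronaphthalen-1-yl]methyl}cyclohexa-1,4-dien-1-olate | COC1=CC(=O)C([O-])=C(C[C@@]2(C)C3=C(CC[C@@H]2C)C(C)(C)CCC3)C1=O.[Na+] | intermediate (not isolated)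
16 | 2-hydroxy-5-methoxy-3-{[(1R,2S)-1,2,5,5-tetramethyl-1,2,3,4,5,6,7,8-octahydronaphthalen-1-yl]methyl}cyclohexa-2,5-diene-1,4-dione | COC1=CC(=O)C(O)=C(C[C@@]2(C)C3=C(CC[C@@H]2C)C(C)(C)CCC3)C1=O | target

Total step count: 9. Longest linear sequence: 9 steps, from (+)-sclareolide 1; 3-methoxyfuran 7 enters at step 6.

Steps most likely to fail

Step 3. The C8 cation may be intercepted by the side-chain acetate oxygen (closure to a tetrahydrofuran), or the shift cascade may stop at the first-formed C8 alkenes or run on past the Δ5(10) stage. The fallback moves the cationic cascade behind the iodination, so that no oxygen nucleophile sits in the side chain. Setting out from 3, silylation of the tertiary alcohol (Et3SiOTf, 2,6-lutidine) should give the silyl ether acetate F1, methanolysis (K2CO3, MeOH) the silyloxy alcohol F2, and I2/PPh3/imidazole the silyloxy iodide F3. BF3·OEt2 should then ionise the tertiary silyl ether and the same hydride and methyl shifts should deliver iodide 6, where the route is rejoined.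

Step 8. Singlet oxygen may attack the Δ5(10) alkene (ene reaction) before the furan is consumed, or the endoperoxide may fragment instead of being reduced. The fallback replaces the oxygen-transfer oxidant by an oxo-chromium oxidant that leaves isolated alkenes alone, and lets the key step correct the geometry. Setting out from 11, pyridinium chlorochromate [C5H5NH][CrO3Cl] (NaOAc, CH2Cl2, rt) should open the methoxyfuran by electrophilic 1,4-oxidation to the trans-diacyl (3Z) enedione F4. Under the NaOMe/MeOH conditions of step 9, addition–elimination of methoxide at C4 should interconvert F4 and 13 while ring closure drains the mixture, so the route is rejoined at quinonoxide 15.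

Step 9. Methoxide may add at C3 and shift the enol ether (loss of the methoxy position), or the polycarbonyl chain may degrade by intermolecular aldol reactions faster than it cyclises. The fallback uses an activated aryl ester closed by an amine base, so that no alkoxide is present. Setting out from 9, lithiation as in step 7 and trapping with phenyl chloroformate should give the phenyl furoate F5, and photooxygenation with Me2S reduction as in step 8 the phenyl keto ester F6. DBU in CH2Cl2 at 0 °C should then close the same C–C bond with phenoxide as leaving group, and mild acidic work-up rejoins the route at target 16.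

Further compounds
F1 | step 3 | 2-[(1R,2R,4aS,8aS)-2,5,5,8a-tetramethyl-2-(triethylsilyloxy)decahydronaphthalen-1-yl]ethyl acetate | CC(=O)OCC[C@H]1[C@](C)(O[Si](CC)(CC)CC)CC[C@H]2C(C)(C)CCC[C@]12C
F2 | step 3 | 2-[(1R,2R,4aS,8aS)-2,5,5,8a-tetramethyl-2-(triethylsilyloxy)decahydronaphthalen-1-yl]ethan-1-ol | OCC[C@H]1[C@](C)(O[Si](CC)(CC)CC)CC[C@H]2C(C)(C)CCC[C@]12C
F3 | step 3 | triethyl{[(1R,2R,4aS,8aS)-1-(2-iodoethyl)-2,5,5,8a-tetramethyldecahydronaphthalen-2-yl]oxy}silane | ICC[C@H]1[C@](C)(O[Si](CC)(CC)CC)CC[C@H]2C(C)(C)CCC[C@]12C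
F4 | step 8 | methyl (3Z)-4-methoxy-2,5-dioxo-7-[(1R,2S)-1,2,5,5-tetramethyl-1,2,3,4,5,6,7,8-octahydronaphthalen-1-yl]hept-3-enoate (acyl groups trans) | COC(=O)C(=O)/C=C(OC)/C(=O)CC[C@@]1(C)C2=C(CC[C@@H]1C)C(C)(C)CCC2
F5 | step 9 | phenyl 4-methoxy-5-{2-[(1R,2S)-1,2,5,5-tetramethyl-1,2,3,4,5,6,7,8-octahydronaphthalen-1-yl]ethyl}furan-2-carboxylate | O=C(Oc1ccccc1)c1cc(OC)c(CC[C@@]2(C)C3=C(CC[C@@H]2C)C(C)(C)CCC3)o1
F6 | step 9 | phenyl (3E)-4-methoxy-2,5-dioxo-7-[(1R,2S)-1,2,5,5-tetramethyl-1,2,3,4,5,6,7,8-octahydronaphthalen-1-yl]hept-3-enoate | O=C(Oc1ccccc1)C(=O)/C=C(OC)\C(=O)CC[C@@]1(C)C2=C(CC[C@@H]1C)C(C)(C)CCC2
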